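I decide to read these runs in molar E, not in percent of the charge.

| flask | X | remark | time |
|---|---|---|---|
| teal | 0.26 M | run made earlier |  |
| red | 0.39 M | run made earlier |  |
| flask | 0.52 M |  | 30 min |

- teal (time / min: E / %): 5.00: 0; 10.0: 4; 15.0: 13; 20.0: 21; 25.0: 29; 30.0: 37
- red (time / min: E / %): 5.00: 4; 10.0: 3; 15.0: 7; 20.0: 13; 25.0: 24; 30.0: 33

(standard deviation of a reading: 1.5 percentage points)

* the E standing at 30 min, as a percentage of the X charged
* the change that raises the amount of E at 30 min, in percent of the X charged most ("none" if none brings more than 2 percentage points) (alpha / delta / none)
* amount of E at 30 min, in percent of the X charged, after alpha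

- X is a solid; its amount is given per volume of the solution
- at the start none of X is in solution

At 20.0 min, teal holds 0.0546 M of E and red 0.0507 M, about the same, though red was charged 1.50 times as much. So I take it that the solid feeds the solution at a rate that does not depend on how much solid lies there, zero order in the solid. I call molar E against time, while solid lasts, the common curve.

By 30.0 min, teal's 0.0962 M stands lower than red's 0.129 M, which I read as teal's solid ending. Taking red's value as the curve and spreading it over the flask's charge gives 24.8%, a floor if red too has begun to drop off.

Doubling the dissolution coefficient doubles the feed at a given gap between solubility and what is dissolved, and at such a gap the flask's feed per charge equals teal's, whose charge is half the flask's. But that gap narrows as the flask's solution fills, so I take teal's 37% as a top mark for alpha, not as its value. At a given dissolved amount, doubling solubility more than doubles the gap, so I choose delta.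

The forecast says 23%, none and 20%, on the reading that “dissolved X holds back its own conversion”. My figures differ from it on all three.

The flask gives 26.1%. The best change is delta, worth 11 percentage points, against 8.6 points for alpha, which reaches 34.7%.

    G → Z (k = 0.00300 s⁻¹)
    Z → Q (k = 0.00220 s⁻¹)
    Q ⇌ E (K = 0.940, k = 0.00170 s⁻¹)
    X ⇌ G, rate k4*(cs4 - [G]) while solid is left; crystals form when [G] > cs4 (solubility = 0.280 M, k = 0.00180 s⁻¹)

The flask's E is 0.136 M, against the 0.129 M carried from red. Dissolution can deliver at most 174% of the charge by 30 min into an empty solution, and the flask's X stands at 38.0% at 15.0 min and 0% at 30.0 min. In the flask at 11.7 min, Q is made 3.30 times faster than it is used up, each step taken net. Held at that molar E, a flask charged 0.646 M reads 21.1%, and the simulated flask at that charge stands 5 points from the present 26.1%.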